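## Structural features

1. The target is a 1,7-diarylheptanoid in which O1 ties C1 and C5 of the heptane chain into one oxane ring (ring atoms O1, C2–C6). Ring A (3-methoxy-4,5-dihydroxyphenyl) is bonded directly to C2, a free hydroxyl sits on C4, and C6 carries a CH2CH2 tether to ring B (3,4-dihydroxyphenyl).
2. The SMILES reads as 2S,4S,6S: the three stereocentres stand in a 1,3,5-relationship, the C2 and C6 substituents are cis (both equatorial in the chair), and the C4 hydroxyl is trans to both, that is, axial.
3. The all-equatorial pattern that acid-mediated ring closures deliver is therefore the wrong C4 epimer.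
4. The fragile groups are the two catechol units (air, base, oxidants), the single aryl methyl ether that must outlive the unmasking of four phenols, and the C2–O1 bond, a p-oxygenated benzylic ether that can ionise under acid or be hydrogenolysed.
5. No single C–C bond is hard; the real difficulty is to build the oxane as one enantiomer with the 2,6-cis/4-axial pattern from few stereocontrolling events, without passing through a configurationally labile benzylic carbinol at C2.
6. The key step exploits the position of C2: it is both benzylic to the electron-rich ring A and alpha to O1, so in an open-chain ArCH2–O–C6 ether its C–H bond is the most hydridic one in the molecule and can be turned into a C2=O1+ oxocarbenium ion by hydride abstraction.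
7. C3–C4, with its oxygen on C4, is the matching enol derivative, so C2–C3 can be made by oxidative union of two electron-rich groups.
8. Only C6, an unactivated dialkyl carbinol carbon, then has to be bought; C2 and C4 are relayed from it.

## Logic of the disconnections

**16 to 15.**
- Bonds cut: the four phenolic O–H groups are traced back to four ArO–CH2Ph bonds.
- Reason: free catechols would not survive the oxidant, bases and hydrides of the route. The ring-A methyl ether also forbids a global dealkylation, so the masking group must leave by a path that O–CH3 cannot follow.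
- Gain: one kind of protecting group, removed in one operation.
- Demand: the forward step must cleave ArO–CH2Ph faster than the ring bond C2–O1.

**15 to 14.**
- Bond cut: C4–H.
- Reason: the axial C4–OH is the less stable epimer and is best set kinetically on the rigid 2,6-diequatorial chair.
- Gain: one stereocentre disappears, and C4 becomes the carbonyl group that the key step delivers.
- Demand: hydride must arrive along the equatorial trajectory.

**14 to 12 (through 13), the key disconnection.**
- Bond cut: C2–C3, which opens the only ring that has to be built and deletes the C2 stereocentre.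
- The route in one sentence: hydride abstraction from the benzylic ether carbon of open-chain 12, and capture of the resulting oxocarbenium ion 13 by its own enol acetate, closes the oxane at C2–C3. The plan drawn first by most chemists condenses a carbonyl component with an unsaturated alcohol under acid, and this sentence does not describe it. Here there is no carbonyl partner and no acid, and the electrophile is made from a C–H bond.
- Gain: a cyclic ketone with two stereocentres becomes an acyclic ether with one. That ether falls apart at a trivial C–O bond into two fragments of equal size.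
- Demand: the oxidant must pick the ring-A ArCH2–O carbon out of all benzylic positions, and C6 must control C2 through a chair.

**12 to 11.**
- Bonds cut: C4–OAc and one C3–H.
- Reason: the enol acetate is a neutral, storable carbon nucleophile that tolerates the oxidant, and a terminal alkyne is its simplest precursor.
- Gain: the nucleophile is reduced to two sp carbons.
- Demand: addition of the carboxylic acid must be Markovnikov.

**11 to 6 + 10.**
- Bond cut: O1–C2.
- Reason: this is the convergent cut, and it needs no stereocontrol because C2 is still a CH2 group.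
- Gain: ring A and ring B are prepared separately in sequences of equal length.
- Demand: O-alkylation of a secondary alkoxide must proceed without touching the O–C6 bond or the terminal alkyne.

**6 to 5.**
- Bond cut: C4–C5.
- Reason: a terminal epoxide accepts acetylide only at its CH2 carbon.
- Gain: C3 and C4 arrive as one cheap C2 unit.
- Demand: the opening must be regioselective and leave C6 untouched.

**5 to 4 to 1 + 2.**
- Bonds cut: first O1–C5 of the epoxide, then the CH2–CH2 bond of the tether next to ring B.
- Reason: 2 supplies C5, C6, O1 and the first tether carbon with the only purchased stereocentre, and its two electrophilic carbons are used one after the other.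
- Gain: two catalogue compounds.
- Demand: the carbon nucleophile must open the epoxide rather than displace chloride, because direct displacement would lead into the enantiomeric series.

**10 to 9 to 8 to 7.**
- Bonds cut: C–Br, the benzylic C–H, and two ArO–CH2Ph bonds.
- Reason: 7 already carries the 3-methoxy-4,5-dioxygenated pattern of ring A, so no aromatic substitution chemistry is needed.
- Demand: only routine functional group changes.

## Other disconnections considered

**Alternative 1:** this is the first plan that comes to mind.
- Cut: O1–C2, C2–C3 and C4–O together.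
- Forward key step: acid-promoted Prins cyclisation of (3S)-1-[3,4-bis(benzyloxy)phenyl]hex-5-en-3-ol A1 with 8 in trifluoroacetic acid, to give the all-cis 4-trifluoroacetate A2.
- Grounds for rejection:
  - The external nucleophile is captured equatorially in the chair cation, so C4 would have the wrong configuration. It would need hydrolysis followed by inversion, or an oxidation/reduction pair.
  - The strongly acidic medium keeps an aryl-stabilised oxocarbenium ion in equilibrium with its 2-oxonia-Cope isomer and with free aldehyde. This opens the way to side-chain exchange and loss of enantiopurity.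
  - The chosen plan generates the same type of cation irreversibly under buffered conditions, ends directly at the C4 ketone, and is shorter after the ring closure.

**Alternative 2:**
- Cut: O1–C2 back to a benzylic CH2.
- Forward key step: oxidation of the free 4'-phenol of the open-chain syn-diol 4-{(3R,5S)-7-[3,4-bis(benzyloxy)phenyl]-3,5-dihydroxyheptyl}-2-(benzyloxy)-6-methoxyphenol A3 (for example with Ag2O) to its p-quinone methide A4. The C6 hydroxyl then adds by 6-exo-trig 1,6-addition. The idea is biomimetic, and C2 would be self-correcting.
- Grounds for rejection: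
  - The key step makes only a C–O bond, so the whole seven-carbon chain and two stereocentres must be in place beforehand.
  - The syn-diol is pseudo-meso, so one catalyst-controlled double reduction of a 1,3-diketone cannot give it. A stepwise asymmetric aldol plus directed reduction would be needed.
  - The 4'-OH must be told apart from the 5'-OH of ring A, which costs extra protecting-group steps.
  - The cyclised product is again a p-hydroxybenzyl ether, at least as oxidisable as A3.
  - The chosen plan forms a C–C bond, is convergent and needs one stereocentre.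

**Alternative 3:**
- Cut: all ring C–H bonds at C2, C3, C5 and C6.
- Forward key step: enantioselective dearomatising hydrogenation of the flat γ-pyrone 2-[3,4-bis(benzyloxy)-5-methoxyphenyl]-6-{2-[3,4-bis(benzyloxy)phenyl]ethyl}-4H-pyran-4-one A5 to 14. The gain in simplicity is large, since no stereocentre exists in the precursor.
- Grounds for rejection:
  - The two faces of A5 differ only through the remote aryl versus arylethyl difference, and there is no directing group.
  - The two C=C bonds would be reduced at different rates.
  - The half-reduced 2-aryl-2,3-dihydropyranone can racemise by retro-oxa-Michael opening.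
  - Heterogeneous catalysts would give racemic material and strip the benzyl groups.
  - The whole absolute stereochemistry would rest on catalyst control for which the mechanism offers no handle, whereas the chosen plan relays it from a purchased centre through a chair.

Key step: step 9

Assumption: compounds 1, 2 and 7 are taken to be catalogue chemicals.

## Steps

Step 1
Reactants: 1 3,4-bis(benzyloxy)benzyl chloride; 2 (S)-epichlorohydrin
Product: 4 (2S)-4-[3,4-bis(benzyloxy)phenyl]-1-chlorobutan-2-ol, via benzylic Grignard reagent 3 (not isolated)
Conditions: Mg turnings, 2-MeTHF, 0 °C, slow addition of 1; then 2, CuI (10 mol %), −40 to 0 °C; aq. NH4Cl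
Reagents that add atoms: none
Why: Grignard formation followed by copper-catalysed SN2 opening of the epoxide at its unsubstituted carbon; the stereocentre of 2 is not touched, so 4 keeps the S configuration. Copper catalysis at low temperature favours epoxide opening over direct displacement of chloride, which would lead into the enantiomeric series.

Step 2
Reactants: 4 (2S)-4-[3,4-bis(benzyloxy)phenyl]-1-chlorobutan-2-ol
Product: 5 (2S)-2-{2-[3,4-bis(benzyloxy)phenyl]ethyl}oxirane
Conditions: powdered NaOH, Et2O, rt
Reagents that add atoms: none
Why: Intramolecular Williamson closure (3-exo-tet) of the chlorohydrin; the C–O bond at the stereocentre is not broken, so the configuration is retained (S).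

Step 3
Reactants: 5 (2S)-2-{2-[3,4-bis(benzyloxy)phenyl]ethyl}oxirane
Product: 6 (3S)-1-[3,4-bis(benzyloxy)phenyl]hex-5-yn-3-ol
Conditions: lithium acetylide ethylenediamine complex, DMSO, rt; H2O quench
Reagents that add atoms: lithium acetylide ethylenediamine complex, [Li+].[C-]#C.NCCN
Why: SN2 opening of a terminal epoxide by acetylide at the CH2 carbon forms C4–C5 and leaves the carbinol centre (future C6) untouched. Aryl benzyl ethers are inert to these conditions.

Step 4
Reactants: 7 3,4-dihydroxy-5-methoxybenzaldehyde
Product: 8 3,4-bis(benzyloxy)-5-methoxybenzaldehyde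
Conditions: BnBr (2.3 equiv), K2CO3, DMF, 60 °C
Reagents that add atoms: benzyl bromide, BrCc1ccccc1
Why: Williamson ether synthesis on both phenols; the aldehyde has no enolisable position and is inert to carbonate.

Step 5
Reactants: 8 3,4-bis(benzyloxy)-5-methoxybenzaldehyde
Product: 9 [3,4-bis(benzyloxy)-5-methoxyphenyl]methanol
Conditions: NaBH4, MeOH/THF, 0 °C
Reagents that add atoms: none
Why: Borohydride reduction of an aromatic aldehyde; no other reducible group is present.

Step 6
Reactants: 9 [3,4-bis(benzyloxy)-5-methoxyphenyl]methanol
Product: 10 3,4-bis(benzyloxy)-5-methoxybenzyl bromide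
Conditions: PBr3 (0.4 equiv), Et2O, 0 °C; used without chromatography
Reagents that add atoms: phosphorus tribromide, BrP(Br)Br
Why: Bromination of a benzylic alcohol through its phosphite ester; 3,4,5-trialkoxybenzyl bromides are handled routinely when kept cold and used promptly.

Step 7
Reactants: 6 (3S)-1-[3,4-bis(benzyloxy)phenyl]hex-5-yn-3-ol; 10 3,4-bis(benzyloxy)-5-methoxybenzyl bromide
Product: 11 (3S)-1-[3,4-bis(benzyloxy)phenyl]hex-5-yn-3-yl 3,4-bis(benzyloxy)-5-methoxybenzyl ether
Conditions: NaH (1.1 equiv), Bu4NI (cat.), THF/DMF, 0 °C to rt
Reagents that add atoms: none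
Why: Williamson ether synthesis; the alcohol is far more acidic than the terminal alkyne, so only the alkoxide forms, and iodide catalysis speeds the SN2 step at the benzylic carbon. The O–C6 bond is not broken, so the S configuration is retained.

Step 8
Reactants: 11 (3S)-1-[3,4-bis(benzyloxy)phenyl]hex-5-yn-3-yl 3,4-bis(benzyloxy)-5-methoxybenzyl ether
Product: 12 (4S)-4-{[3,4-bis(benzyloxy)-5-methoxybenzyl]oxy}-6-[3,4-bis(benzyloxy)phenyl]hex-1-en-2-yl acetate
Conditions: AcOH (2 equiv), [RuCl2(p-cymene)]2 (2 mol %), P(2-furyl)3 (4 mol %), Na2CO3 (cat.), toluene, 80 °C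
Reagents that add atoms: acetic acid, CC(=O)O
Why: Ruthenium-catalysed Markovnikov hydroacyloxylation of a terminal alkyne; the combination of an electron-poor phosphine and carbonate base directs the carboxylate to the internal carbon. The nearly neutral medium leaves all ethers and the stereocentre untouched.

Step 9
Reactants: 12 (4S)-4-{[3,4-bis(benzyloxy)-5-methoxybenzyl]oxy}-6-[3,4-bis(benzyloxy)phenyl]hex-1-en-2-yl acetate
Product: 14 (2S,6S)-2-[3,4-bis(benzyloxy)-5-methoxyphenyl]-6-{2-[3,4-bis(benzyloxy)phenyl]ethyl}oxan-4-one, via oxocarbenium ion pair 13 (not isolated)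
Conditions: DDQ (1.3 equiv), 2,6-dichloropyridine, 4 Å MS, ClCH2CH2Cl, 0 °C to rt; aq. NaHCO3
Reagents that add atoms: none
Why: DDQ forms a charge-transfer complex with the trialkoxyaryl ring A of 12 and takes an electron and then a hydrogen atom (net hydride) from the ArCH2–O carbon, giving the (E)-oxocarbenium ion 13 paired with the DDQH anion. The terminal CH2 of the tethered enol acetate then attacks C2 and forms C2–C3; transfer of the acetyl cation to the DDQH anion makes the closure irreversible and leaves the C4 ketone. The closest known reaction type is the DDQ-mediated oxidative C–H cleavage/cyclisation of benzylic ethers that carry an enol acetate, which gives 2,6-cis-tetrahydropyran-4-ones. The only ring closed is the oxane, in a 6-endo-trig mode at the C2=O1+ bond (enol-endo at the nucleophile), the same geometry as a Prins closure. The only new stereocentre, C2, is controlled by C6: in the chair transition state the arylethyl chain on C6 is equatorial and the aryl group of the (E)-oxocarbenium ion is pseudo-equatorial, so H2 and H6 both end up axial (2,6-cis, 6S gives 2S). C6 is neither benzylic nor allylic and cannot ionise, and a 2-oxonia-Cope shift would run uphill from the aryl-conjugated cation to an alkyl-substituted one through the same chair, so the bought configuration should be kept. The step needs site selectivity among the benzylic C–H bonds: only the ArCH2–O carbon of ring A gives a cation stabilised by both an ether oxygen lone pair and a p-alkoxyaryl group, whereas the ring-B CH2 lacks the oxygen and the four PhCH2–OAr carbons carry an unactivated phenyl ring and an oxygen whose lone pair is tied up in the arene. 2,6-Dichloropyridine and molecular sieves keep acid and water away, which would otherwise divert 13 to 8 and the free alcohol.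

Step 10
Reactants: 14 (2S,6S)-2-[3,4-bis(benzyloxy)-5-methoxyphenyl]-6-{2-[3,4-bis(benzyloxy)phenyl]ethyl}oxan-4-one
Product: 15 (2S,4S,6S)-2-[3,4-bis(benzyloxy)-5-methoxyphenyl]-6-{2-[3,4-bis(benzyloxy)phenyl]ethyl}oxan-4-ol
Conditions: L-Selectride (1.3 equiv), THF, −78 °C; then NaOH, H2O2, 0 °C
Reagents that add atoms: none
Why: Substrate-controlled ketone reduction with a bulky trialkylborohydride; the chair is locked by the two equatorial groups, and the axial hydrogens on C2 and C6 block the axial trajectory. Hydride therefore arrives equatorially and the C4 hydroxyl becomes axial, trans to both substituents (4S).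

Step 11
Reactants: 15 (2S,4S,6S)-2-[3,4-bis(benzyloxy)-5-methoxyphenyl]-6-{2-[3,4-bis(benzyloxy)phenyl]ethyl}oxan-4-ol
Product: 16 (2S,4S,6S)-2-(3,4-dihydroxy-5-methoxyphenyl)-6-[2-(3,4-dihydroxyphenyl)ethyl]oxan-4-ol
Conditions: H2 (1 atm), 10 % Pd/C, EtOAc/MeOH, rt, stopped at full conversion; filtration and concentration under argon
Reagents that add atoms: none
Why: Catalytic hydrogenolysis of four aryl benzyl ethers; the exposed PhCH2–OAr bonds with a phenoxide leaving group should be cleaved well before the hindered secondary C2–O1 bond inside the ring. The methyl ether, the secondary alcohol and all three stereocentres are untouched.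

## Compound list

1 | 3,4-bis(benzyloxy)benzyl chloride | ClCc1ccc(OCc2ccccc2)c(OCc2ccccc2)c1 | starting material
2 | (S)-epichlorohydrin, (2S)-2-(chloromethyl)oxirane | ClC[C@@H]1CO1 | starting material
3 | [3,4-bis(benzyloxy)benzyl]magnesium chloride | Cl[Mg]Cc1ccc(OCc2ccccc2)c(OCc2ccccc2)c1 | intermediate
4 | (2S)-4-[3,4-bis(benzyloxy)phenyl]-1-chlorobutan-2-ol | ClC[C@@H](O)CCc1ccc(OCc2ccccc2)c(OCc2ccccc2)c1 | intermediate
5 | (2S)-2-{2-[3,4-bis(benzyloxy)phenyl]ethyl}oxirane | C1O[C@H]1CCc2ccc(OCc3ccccc3)c(OCc3ccccc3)c2 | intermediate
6 | (3S)-1-[3,4-bis(benzyloxy)phenyl]hex-5-yn-3-ol | C#CC[C@@H](O)CCc1ccc(OCc2ccccc2)c(OCc2ccccc2)c1 | intermediate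
7 | 3,4-dihydroxy-5-methoxybenzaldehyde | COc1cc(C=O)cc(O)c1O | starting material
8 | 3,4-bis(benzyloxy)-5-methoxybenzaldehyde | COc1cc(C=O)cc(OCc2ccccc2)c1OCc3ccccc3 | intermediate
9 | [3,4-bis(benzyloxy)-5-methoxyphenyl]methanol | COc1cc(CO)cc(OCc2ccccc2)c1OCc3ccccc3 | intermediate
10 | 3,4-bis(benzyloxy)-5-methoxybenzyl bromide | COc1cc(CBr)cc(OCc2ccccc2)c1OCc3ccccc3 | intermediate
11 | (3S)-1-[3,4-bis(benzyloxy)phenyl]hex-5-yn-3-yl 3,4-bis(benzyloxy)-5-methoxybenzyl ether | C#CC[C@@H](OCc1cc(OC)c(OCc2ccccc2)c(OCc2ccccc2)c1)CCc1ccc(OCc2ccccc2)c(OCc2ccccc2)c1 | intermediate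
12 | (4S)-4-{[3,4-bis(benzyloxy)-5-methoxybenzyl]oxy}-6-[3,4-bis(benzyloxy)phenyl]hex-1-en-2-yl acetate | CC(=O)OC(=C)C[C@@H](OCc1cc(OC)c(OCc2ccccc2)c(OCc2ccccc2)c1)CCc1ccc(OCc2ccccc2)c(OCc2ccccc2)c1 | intermediate
13 | (E)-oxocarbenium ion from 12 (C2=O1+), ion pair with the DDQH anion | CC(=O)OC(=C)C[C@@H](/[O+]=C/c1cc(OC)c(OCc2ccccc2)c(OCc2ccccc2)c1)CCc1ccc(OCc2ccccc2)c(OCc2ccccc2)c1.[O-]c1c(Cl)c(Cl)c(O)c(C#N)c1C#N | intermediate
14 | (2S,6S)-2-[3,4-bis(benzyloxy)-5-methoxyphenyl]-6-{2-[3,4-bis(benzyloxy)phenyl]ethyl}oxan-4-one | COc1cc([C@@H]2CC(=O)C[C@H](CCc3ccc(OCc4ccccc4)c(OCc4ccccc4)c3)O2)cc(OCc5ccccc5)c1OCc6ccccc6 | intermediate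
15 | (2S,4S,6S)-2-[3,4-bis(benzyloxy)-5-methoxyphenyl]-6-{2-[3,4-bis(benzyloxy)phenyl]ethyl}oxan-4-ol | COc1cc([C@@H]2C[C@@H](O)C[C@H](CCc3ccc(OCc4ccccc4)c(OCc4ccccc4)c3)O2)cc(OCc5ccccc5)c1OCc6ccccc6 | intermediate
16 | (2S,4S,6S)-2-(3,4-dihydroxy-5-methoxyphenyl)-6-[2-(3,4-dihydroxyphenyl)ethyl]oxan-4-ol | COc1cc([C@@H]2C[C@@H](O)C[C@H](CCc3ccc(O)c(O)c3)O2)cc(O)c1O | target

## Step count and least certain steps

Total step count: 11. Longest linear sequence: 8 steps (steps 1–3 or steps 4–6, then steps 7–11).

**Step 9 (key step).** Three things are most likely to go wrong.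
- Hydride abstraction may be slow or occur at the wrong site. Ring B is at least as easily oxidised to its radical cation as ring A, whose central alkoxy group is twisted out of conjugation.
- The product may be over-oxidised at its remaining C2–H bond.
- The ether may be cleaved hydrolytically by adventitious water.

The fallback gives up the C–H oxidation and makes the cation by condensation.
- It sets out from 5 and 8.
- Copper-catalysed opening of 5 with the vinyl Grignard reagent from 2-bromo-3-(trimethylsilyl)propene should give the hydroxy allylsilane (3S)-1-[3,4-bis(benzyloxy)phenyl]-5-[(trimethylsilyl)methyl]hex-5-en-3-ol F1.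
- TMSOTf-promoted union of F1 with 8 at −78 °C (intramolecular silyl-modified Sakurai annulation, same chair, 2,6-cis) should give the 4-methylidene oxane (2S,6S)-2-[3,4-bis(benzyloxy)-5-methoxyphenyl]-6-{2-[3,4-bis(benzyloxy)phenyl]ethyl}-4-methylideneoxane F2.
- Lemieux–Johnson cleavage (cat. OsO4, NaIO4, 2,6-lutidine) brings the material back to the route at 14.

**Step 1.** Two things may go wrong.
- Wurtz-type homocoupling may occur during formation of the electron-rich benzylic Grignard reagent.
- Some direct displacement of chloride in 2 would erode the enantiomeric purity.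

The fallback reverses the polarity and sets the stereocentre by catalysis.
- It sets out from 1, used as the electrophile.
- Coupling with allylmagnesium bromide should give 4-[3,4-bis(benzyloxy)phenyl]but-1-ene F3.
- Epoxidation with mCPBA gives the racemic 2-{2-[3,4-bis(benzyloxy)phenyl]ethyl}oxirane F4.
- Hydrolytic kinetic resolution follows, using the enantiomer of the (salen)Co(III) catalyst that consumes the R epoxide. It turns that half into (2R)-4-[3,4-bis(benzyloxy)phenyl]butane-1,2-diol F5 and leaves the S epoxide, so the route is rejoined at 5.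

**Step 10.** The risk is poor facial selectivity. The oxane ring is flatter than a cyclohexane, and the steric bias against axial attack comes only from two axial hydrogens.

The fallback accepts the opposite selectivity and inverts.
- It sets out from 14.
- NaBH4 in MeOH should give mainly the equatorial alcohol (2S,4R,6S)-2-[3,4-bis(benzyloxy)-5-methoxyphenyl]-6-{2-[3,4-bis(benzyloxy)phenyl]ethyl}oxan-4-ol F6.
- Mitsunobu inversion with 4-nitrobenzoic acid, PPh3 and DIAD gives the axial ester (2S,4S,6S)-2-[3,4-bis(benzyloxy)-5-methoxyphenyl]-6-{2-[3,4-bis(benzyloxy)phenyl]ethyl}oxan-4-yl 4-nitrobenzoate F7.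
- Methanolysis with K2CO3 in MeOH returns to the route at 15.

**Step 11.** Two things may go wrong.
- The ring may open by hydrogenolysis at the benzylic C2–O1 bond once ring A has become a free, strongly donating phenol.
- The catechols may be oxidised by air during isolation.

The fallback gives up reduction altogether.
- It sets out from 15.
- BCl3 with pentamethylbenzene as benzyl cation scavenger in CH2Cl2 at −78 °C should transfer the four benzyl groups to the scavenger while the methyl ether stays.
- Any reversible ionisation at C2 would reclose to the more stable 2,6-cis ring.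
- The route is rejoined at 16. This fallback makes no new compound (F0).

## Further compounds

F1 | step 9 | (3S)-1-[3,4-bis(benzyloxy)phenyl]-5-[(trimethylsilyl)methyl]hex-5-en-3-ol | C=C(C[Si](C)(C)C)C[C@@H](O)CCc1ccc(OCc2ccccc2)c(OCc2ccccc2)c1
F2 | step 9 | (2S,6S)-2-[3,4-bis(benzyloxy)-5-methoxyphenyl]-6-{2-[3,4-bis(benzyloxy)phenyl]ethyl}-4-methylideneoxane | COc1cc([C@@H]2CC(=C)C[C@H](CCc3ccc(OCc4ccccc4)c(OCc4ccccc4)c3)O2)cc(OCc5ccccc5)c1OCc6ccccc6
F3 | step 1 | 4-[3,4-bis(benzyloxy)phenyl]but-1-ene | C=CCCc1ccc(OCc2ccccc2)c(OCc2ccccc2)c1
F4 | step 1 | racemic 2-{2-[3,4-bis(benzyloxy)phenyl]ethyl}oxirane | C1OC1CCc2ccc(OCc3ccccc3)c(OCc3ccccc3)c2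
F5 | step 1 | (2R)-4-[3,4-bis(benzyloxy)phenyl]butane-1,2-diol | OC[C@H](O)CCc1ccc(OCc2ccccc2)c(OCc2ccccc2)c1
F6 | step 10 | (2S,4R,6S)-2-[3,4-bis(benzyloxy)-5-methoxyphenyl]-6-{2-[3,4-bis(benzyloxy)phenyl]ethyl}oxan-4-ol | COc1cc([C@@H]2C[C@H](O)C[C@H](CCc3ccc(OCc4ccccc4)c(OCc4ccccc4)c3)O2)cc(OCc5ccccc5)c1OCc6ccccc6
F7 | step 10 | (2S,4S,6S)-2-[3,4-bis(benzyloxy)-5-methoxyphenyl]-6-{2-[3,4-bis(benzyloxy)phenyl]ethyl}oxan-4-yl 4-nitrobenzoate | COc1cc([C@@H]2C[C@@H](OC(=O)c3ccc(cc3)[N+](=O)[O-])C[C@H](CCc4ccc(OCc5ccccc5)c(OCc5ccccc5)c4)O2)cc(OCc6ccccc6)c1OCc7ccccc7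
F0 | step 11 | none | none
A1 | alternative 1 | (3S)-1-[3,4-bis(benzyloxy)phenyl]hex-5-en-3-ol | C=CC[C@@H](O)CCc1ccc(OCc2ccccc2)c(OCc2ccccc2)c1
A2 | alternative 1 | (2S,4R,6S)-2-[3,4-bis(benzyloxy)-5-methoxyphenyl]-6-{2-[3,4-bis(benzyloxy)phenyl]ethyl}oxan-4-yl trifluoroacetate | COc1cc([C@@H]2C[C@H](OC(=O)C(F)(F)F)C[C@H](CCc3ccc(OCc4ccccc4)c(OCc4ccccc4)c3)O2)cc(OCc5ccccc5)c1OCc6ccccc6
A3 | alternative 2 | 4-{(3R,5S)-7-[3,4-bis(benzyloxy)phenyl]-3,5-dihydroxyheptyl}-2-(benzyloxy)-6-methoxyphenol | COc1cc(CC[C@@H](O)C[C@H](CCc2ccc(OCc3ccccc3)c(OCc3ccccc3)c2)O)cc(OCc4ccccc4)c1O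
A4 | alternative 2 | p-quinone methide of A3, 2-(benzyloxy)-4-{(3R,5S)-7-[3,4-bis(benzyloxy)phenyl]-3,5-dihydroxyheptylidene}-6-methoxycyclohexa-2,5-dien-1-one | COC1=CC(=CC[C@@H](O)C[C@H](CCc2ccc(OCc3ccccc3)c(OCc3ccccc3)c2)O)C=C(OCc4ccccc4)C1=O
A5 | alternative 3 | 2-[3,4-bis(benzyloxy)-5-methoxyphenyl]-6-{2-[3,4-bis(benzyloxy)phenyl]ethyl}-4H-pyran-4-one | COc1cc(-c2cc(=O)cc(CCc3ccc(OCc4ccccc4)c(OCc4ccccc4)c3)o2)cc(OCc5ccccc5)c1OCc6ccccc6
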